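The route rests on the bond between C6 of the tetrahydropyran-2-one ring (the carbon on ring oxygen O1) and the methyl-bearing side-chain carbon C2′. It is made by a strain-release 1,2-metallate shift: a trans-lithiated (R)-terminal epoxide captures the secondary boronic ester of the anti-1,3-dimethyl octenyl chain, and opening of the oxirane drives migration of C2′ from boron to carbon. One operation forms C6–C2′, sets C6, and delivers the syn C5/C6 dioxygen pattern of the lactone ring already differentiated (C5–OSiEt3, C6–B then OH). The precursor is an ate complex of oxirane and boronate. Oxidative lactonisation and acylation with the dienoic acid finish the target.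

Key step: step 8

Remark: ring atoms are O1, C2(=O), C3, C4, C5 (acyloxy carbon), C6; the octenyl chain is C1′–C8′ with C2′ on C6. Compounds 1, 4 and 26 and both sparteine enantiomers are taken as catalogue items.

Step 1
Reactants: 1 (Z)-2-(but-2-en-2-yl)-4,4,5,5-tetramethyl-1,3,2-dioxaborolane
Product: 3 (E)-4,4,5,5-tetramethyl-2-(2-methylbut-2-en-1-yl)-1,3,2-dioxaborolane, via chloromethyl boronate complex 2 (not isolated)
Conditions: BrCH2Cl, n-BuLi, THF, −78 °C to rt
Reagents that add atoms: bromochloromethane ClCBr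
Why: Matteson homologation: chloromethyllithium generated in situ adds to boron and the alkenyl group should shift 1,2 with loss of chloride and retention of alkene geometry, giving the (E)-allylic boronic ester.

Step 2
Reactants: 3 (E)-4,4,5,5-tetramethyl-2-(2-methylbut-2-en-1-yl)-1,3,2-dioxaborolane; 4 ethyl 2,4,6-triisopropylbenzoate
Product: 7 4,4,5,5-tetramethyl-2-[(2S,4E)-4-methylhex-4-en-2-yl]-1,3,2-dioxaborolane, via (R)-1-lithioethyl triisopropylbenzoate 5 (not isolated), via lithium boronate complex 6 (not isolated)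
Conditions: 4, s-BuLi, (+)-sparteine, Et2O, −78 °C; then 3, −78 °C to reflux
Reagents that add atoms: none
Why: Sparteine-mediated lithiation–borylation: (+)-sparteine should direct removal of the pro-R proton, the boronic ester is captured with retention and the allylic CH2 migrates with inversion at the carbenoid carbon, so the ligand sets the (S) boron-bearing centre (future C4′).

Step 3
Reactants: 7 4,4,5,5-tetramethyl-2-[(2S,4E)-4-methylhex-4-en-2-yl]-1,3,2-dioxaborolane
Product: 9 2-[(2R,4E)-2,4-dimethylhex-4-en-1-yl]-4,4,5,5-tetramethyl-1,3,2-dioxaborolane, via chloromethyl boronate complex 8 (not isolated)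
Conditions: BrCH2Cl, n-BuLi, Et2O, −78 °C to rt
Reagents that add atoms: bromochloromethane ClCBr
Why: Matteson one-carbon homologation in which the secondary alkyl group migrates with retention, so C4′ keeps its configuration while becoming an all-carbon centre.

Step 4
Reactants: 9 2-[(2R,4E)-2,4-dimethylhex-4-en-1-yl]-4,4,5,5-tetramethyl-1,3,2-dioxaborolane; 4 ethyl 2,4,6-triisopropylbenzoate
Product: 12 2-[(2R,4R,6E)-4,6-dimethyloct-6-en-2-yl]-4,4,5,5-tetramethyl-1,3,2-dioxaborolane, via (S)-1-lithioethyl triisopropylbenzoate 10 (not isolated), via lithium boronate complex 11 (not isolated)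
Conditions: 4, s-BuLi, (−)-sparteine, Et2O, −78 °C; then 9, −78 °C to reflux
Reagents that add atoms: none
Why: Second lithiation–borylation under reagent control: (−)-sparteine should give the (S)-lithiated ester, and retentive borylation followed by invertive 1,2-shift of the primary alkyl group sets the (R) boron-bearing centre (future C2′) anti to the C4′ methyl.

Step 5
Reactants: 13 pent-4-en-1-ol
Product: 14 1-methoxy-4-[(pent-4-en-1-yloxy)methyl]benzene
Conditions: NaH, 4-methoxybenzyl chloride, Bu4NI (cat.), THF/DMF, 0 °C to rt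
Reagents that add atoms: 4-methoxybenzyl chloride COc1ccc(CCl)cc1
Why: Williamson ether synthesis on the primary alkoxide; the PMB ether masks the future lactone carbon C2 as a base-stable group.

Step 6
Reactants: 14 1-methoxy-4-[(pent-4-en-1-yloxy)methyl]benzene
Product: 15 rac-2-{3-[(4-methoxybenzyl)oxy]propyl}oxirane
Conditions: mCPBA, NaHCO3, CH2Cl2, 0 °C to rt
Reagents that add atoms: 3-chloroperbenzoic acid OOC(=O)c1cccc(Cl)c1
Why: Prilezhaev epoxidation of the only alkene gives the racemic terminal epoxide.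

Step 7
Reactants: 15 rac-2-{3-[(4-methoxybenzyl)oxy]propyl}oxirane
Product: 16 (R)-2-{3-[(4-methoxybenzyl)oxy]propyl}oxirane
Conditions: (R,R)-(salen)Co(OAc) [salen = N,N′-bis(3,5-di-tert-butylsalicylidene)-1,2-cyclohexanediamine dianion] (0.5 mol %), H2O (0.55 equiv), THF, 0 °C to rt
Reagents that add atoms: none
Why: Hydrolytic kinetic resolution: the trivalent cobalt salen acetate, used as the enantiomer that hydrolyses the (S)-epoxide, should leave the (R)-epoxide whose stereocentre becomes C5 of the lactone.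

Step 8
Reactants: 12 2-[(2R,4R,6E)-4,6-dimethyloct-6-en-2-yl]-4,4,5,5-tetramethyl-1,3,2-dioxaborolane; 16 (R)-2-{3-[(4-methoxybenzyl)oxy]propyl}oxirane
Product: 20 (4R,5R,6R,8R,10E)-1-[(4-methoxybenzyl)oxy]-6,8,10-trimethyl-4-(triethylsilyloxy)dodec-10-en-5-ol, via trans-lithiated epoxide 17 (not isolated), via oxiranyl boronate complex 18 (not isolated), via silyloxy boronic ester 19 (not isolated)
Conditions: 12, 16, LiTMP (from TMPH, n-BuLi), THF, −30 °C; Et3SiOTf, −30 °C to rt; then NaOH, H2O2, THF/H2O, 0 °C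
Reagents that add atoms: triethylsilyl trifluoromethanesulfonate CC[Si](CC)(CC)OS(=O)(=O)C(F)(F)F; hydrogen peroxide OO
Why: LiTMP should remove the terminal oxirane proton trans to the alkyl chain, and the short-lived oxiranyl lithium is trapped at once by boronic ester 12 with retention to give ate complex 18. Release of oxirane strain, assisted by the silyl triflate on oxygen, then drives an anti-periplanar 1,2-shift of C2′ from boron to carbon with cleavage of the C–O bond, forming the C6–C2′ bond and the C5 silyl ether, after which peroxide replaces boron by hydroxyl with retention. The closest known reaction type is the homologation of boronic esters with lithiated terminal epoxides, a Matteson-type 1,2-metallate rearrangement with the epoxide oxygen as leaving group. No ring is closed here: the three-membered ring is opened and the six-membered lactone is closed later in step 10. The new centre C6 is controlled by the epoxide stereocentre through trans-lithiation, retentive borylation, invertive migration and retentive oxidation, which together give the syn C5/C6 relationship, while C5 comes unchanged from 16 and C2′ migrates with retention. The step needs borylation to outrun β-elimination and carbenoid dimerisation, secured by the hindered amide base with the boronic ester present from the start, and it needs the β-oxido boronate not to collapse to an alkene, secured by silylation.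

Step 9
Reactants: 20 (4R,5R,6R,8R,10E)-1-[(4-methoxybenzyl)oxy]-6,8,10-trimethyl-4-(triethylsilyloxy)dodec-10-en-5-ol
Product: 21 (4R,5R,6R,8R,10E)-6,8,10-trimethyl-4-(triethylsilyloxy)dodec-10-ene-1,5-diol
Conditions: DDQ, CH2Cl2/pH 7 buffer, 0 °C
Reagents that add atoms: none
Why: Oxidative cleavage of the PMB ether by DDQ (benzylic hydride abstraction then hydrolysis) should free the primary alcohol without touching the silyl ether or the trisubstituted alkene.

Step 10
Reactants: 21 (4R,5R,6R,8R,10E)-6,8,10-trimethyl-4-(triethylsilyloxy)dodec-10-ene-1,5-diol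
Product: 24 (5R,6R)-6-[(2R,4R,6E)-4,6-dimethyloct-6-en-2-yl]-5-(triethylsilyloxy)tetrahydro-2H-pyran-2-one, via hydroxy aldehyde 22 (not isolated), via lactol 23 (not isolated)
Conditions: TEMPO (cat.), PhI(OAc)2, CH2Cl2, rt
Reagents that add atoms: none
Why: Oxoammonium-mediated oxidative lactonisation: the primary alcohol is oxidised selectively, the aldehyde closes with the C6 hydroxyl to the six-membered lactol (the C5 oxygen is silylated, so no five-membered ring can form) and this is oxidised on to the δ-lactone.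

Step 11
Reactants: 24 (5R,6R)-6-[(2R,4R,6E)-4,6-dimethyloct-6-en-2-yl]-5-(triethylsilyloxy)tetrahydro-2H-pyran-2-one
Product: 25 (5R,6R)-6-[(2R,4R,6E)-4,6-dimethyloct-6-en-2-yl]-5-hydroxytetrahydro-2H-pyran-2-one
Conditions: HF·pyridine, pyridine, THF, 0 °C
Reagents that add atoms: none
Why: Buffered fluoride cleavage of the secondary triethylsilyl ether should free the C5 hydroxyl under conditions too mild for lactone opening or ring contraction.

Step 12
Reactants: 26 (5S)-5-{[(1S,2R,5S)-2-isopropyl-5-methylcyclohexyl]oxy}furan-2(5H)-one; 27 (2-methylprop-1-en-1-yl)magnesium bromide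
Product: 28 (4R,5S)-5-{[(1S,2R,5S)-2-isopropyl-5-methylcyclohexyl]oxy}-4-(2-methylprop-1-en-1-yl)dihydrofuran-2(3H)-one
Conditions: CuBr·SMe2 (10 mol %), THF, −78 to −40 °C; aq. NH4Cl
Reagents that add atoms: none
Why: Copper-catalysed 1,4-addition of the alkenyl Grignard reagent to the γ-alkoxybutenolide should occur anti to the menthyloxy group (auxiliary control), setting the (R) centre of the acid fragment.

Step 13
Reactants: 28 (4R,5S)-5-{[(1S,2R,5S)-2-isopropyl-5-methylcyclohexyl]oxy}-4-(2-methylprop-1-en-1-yl)dihydrofuran-2(3H)-one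
Product: 29 (R)-2-(2-methylprop-1-en-1-yl)butane-1,4-diol
Conditions: LiAlH4, THF, 0 °C to rt
Reagents that add atoms: none
Why: Hydride reduction of the lactone and of the aldehyde unmasked from the acetal carbon gives the 2-substituted butane-1,4-diol and releases the menthol auxiliary; the stereocentre is not involved.

Step 14
Reactants: 29 (R)-2-(2-methylprop-1-en-1-yl)butane-1,4-diol
Product: 30 (R)-1,4-bis(tert-butyldimethylsilyloxy)-2-(2-methylprop-1-en-1-yl)butane
Conditions: TBSCl, imidazole, DMF, rt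
Reagents that add atoms: tert-butyldimethylsilyl chloride CC(C)(C)[Si](C)(C)Cl
Why: Standard silylation of both primary alcohols.

Step 15
Reactants: 30 (R)-1,4-bis(tert-butyldimethylsilyloxy)-2-(2-methylprop-1-en-1-yl)butane
Product: 32 (2E,4R)-6-(tert-butyldimethylsilyloxy)-4-[(tert-butyldimethylsilyloxy)methyl]-2-methylhex-2-enal, via allylic alcohol 31 (not isolated)
Conditions: SeO2 (cat.), t-BuOOH, salicylic acid (cat.), CH2Cl2, rt; then MnO2, CH2Cl2
Reagents that add atoms: tert-butyl hydroperoxide CC(C)(C)OO; selenium dioxide O=[Se]=O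
Why: Riley allylic oxidation: the ene reaction and 2,3-shift of selenium dioxide should oxidise the methyl group trans to the chain on the more substituted alkene carbon, and manganese dioxide takes the allylic alcohol on to the (E)-enal.

Step 16
Reactants: 32 (2E,4R)-6-(tert-butyldimethylsilyloxy)-4-[(tert-butyldimethylsilyloxy)methyl]-2-methylhex-2-enal; 33 malonic acid
Product: 35 (2E,4E,6R)-8-(tert-butyldimethylsilyloxy)-6-[(tert-butyldimethylsilyloxy)methyl]-4-methylocta-2,4-dienoic acid, via alkylidenemalonic acid 34 (not isolated)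
Conditions: pyridine, piperidine (cat.), 70 °C
Reagents that add atoms: none
Why: Knoevenagel–Doebner condensation with decarboxylation should give the (2E)-acid directly, extending the (E)-enal to the (2E,4E)-dienoic acid.

Step 17
Reactants: 25 (5R,6R)-6-[(2R,4R,6E)-4,6-dimethyloct-6-en-2-yl]-5-hydroxytetrahydro-2H-pyran-2-one; 35 (2E,4E,6R)-8-(tert-butyldimethylsilyloxy)-6-[(tert-butyldimethylsilyloxy)methyl]-4-methylocta-2,4-dienoic acid
Product: 37 (2R,3R)-2-[(2R,4R,6E)-4,6-dimethyloct-6-en-2-yl]-6-oxotetrahydro-2H-pyran-3-yl (2E,4E,6R)-8-(tert-butyldimethylsilyloxy)-6-[(tert-butyldimethylsilyloxy)methyl]-4-methylocta-2,4-dienoate, via mixed anhydride 36 (not isolated)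
Conditions: 35, 2,4,6-trichlorobenzoyl chloride, Et3N, toluene, rt; then 25, DMAP, rt
Reagents that add atoms: none
Why: Yamaguchi esterification: the mixed anhydride acylates DMAP and then the secondary C5 hydroxyl with retention, joining the two halves.

Step 18
Reactants: 37 (2R,3R)-2-[(2R,4R,6E)-4,6-dimethyloct-6-en-2-yl]-6-oxotetrahydro-2H-pyran-3-yl (2E,4E,6R)-8-(tert-butyldimethylsilyloxy)-6-[(tert-butyldimethylsilyloxy)methyl]-4-methylocta-2,4-dienoate
Product: 38 (2R,3R)-2-[(2R,4R,6E)-4,6-dimethyloct-6-en-2-yl]-6-oxotetrahydro-2H-pyran-3-yl (2E,4E,6R)-8-hydroxy-6-(hydroxymethyl)-4-methylocta-2,4-dienoate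
Conditions: HF·pyridine, pyridine, THF, 0 °C to rt
Reagents that add atoms: none
Why: Fluoride cleavage of the two primary silyl ethers under buffered conditions should leave both esters and all alkenes intact and give the target.

Compound list
1 | (Z)-2-(but-2-en-2-yl)-4,4,5,5-tetramethyl-1,3,2-dioxaborolane | C/C=C(\C)B1OC(C)(C)C(C)(C)O1 | starting material
2 | lithium [(Z)-but-2-en-2-yl](chloromethyl)(pinacolato)borate | C/C=C(\C)[B-]1(CCl)OC(C)(C)C(C)(C)O1.[Li+] | intermediate
3 | (E)-4,4,5,5-tetramethyl-2-(2-methylbut-2-en-1-yl)-1,3,2-dioxaborolane | C/C=C(\C)CB1OC(C)(C)C(C)(C)O1 | intermediate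
4 | ethyl 2,4,6-triisopropylbenzoate | CCOC(=O)c1c(C(C)C)cc(C(C)C)cc1C(C)C | starting material
5 | (R)-1-lithioethyl 2,4,6-triisopropylbenzoate, (+)-sparteine complex | [Li][C@H](C)OC(=O)c1c(C(C)C)cc(C(C)C)cc1C(C)C | intermediate
6 | lithium [(E)-2-methylbut-2-en-1-yl][(R)-1-(2,4,6-triisopropylbenzoyloxy)ethyl](pinacolato)borate | C/C=C(\C)C[B-]1(OC(C)(C)C(C)(C)O1)[C@H](C)OC(=O)c2c(C(C)C)cc(C(C)C)cc2C(C)C.[Li+] | intermediate
7 | 4,4,5,5-tetramethyl-2-[(2S,4E)-4-methylhex-4-en-2-yl]-1,3,2-dioxaborolane | C/C=C(\C)C[C@H](C)B1OC(C)(C)C(C)(C)O1 | intermediate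
8 | lithium (chloromethyl)[(2S,4E)-4-methylhex-4-en-2-yl](pinacolato)borate | C/C=C(\C)C[C@H](C)[B-]1(CCl)OC(C)(C)C(C)(C)O1.[Li+] | intermediate
9 | 2-[(2R,4E)-2,4-dimethylhex-4-en-1-yl]-4,4,5,5-tetramethyl-1,3,2-dioxaborolane | C/C=C(\C)C[C@H](C)CB1OC(C)(C)C(C)(C)O1 | intermediate
10 | (S)-1-lithioethyl 2,4,6-triisopropylbenzoate, (−)-sparteine complex | [Li][C@@H](C)OC(=O)c1c(C(C)C)cc(C(C)C)cc1C(C)C | intermediate
11 | lithium [(2R,4E)-2,4-dimethylhex-4-en-1-yl][(S)-1-(2,4,6-triisopropylbenzoyloxy)ethyl](pinacolato)borate | C/C=C(\C)C[C@H](C)C[B-]1(OC(C)(C)C(C)(C)O1)[C@@H](C)OC(=O)c2c(C(C)C)cc(C(C)C)cc2C(C)C.[Li+] | intermediate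
12 | 2-[(2R,4R,6E)-4,6-dimethyloct-6-en-2-yl]-4,4,5,5-tetramethyl-1,3,2-dioxaborolane | C/C=C(\C)C[C@H](C)C[C@@H](C)B1OC(C)(C)C(C)(C)O1 | intermediate
13 | pent-4-en-1-ol | C=CCCCO | starting material
14 | 1-methoxy-4-[(pent-4-en-1-yloxy)methyl]benzene | C=CCCCOCc1ccc(OC)cc1 | intermediate
15 | rac-2-{3-[(4-methoxybenzyl)oxy]propyl}oxirane | COc1ccc(COCCCC2CO2)cc1 | intermediate
16 | (R)-2-{3-[(4-methoxybenzyl)oxy]propyl}oxirane | COc1ccc(COCCC[C@@H]2CO2)cc1 | intermediate
17 | (2R,3R)-2-lithio-3-{3-[(4-methoxybenzyl)oxy]propyl}oxirane (lithium trans to the chain) | [Li][C@H]1O[C@@H]1CCCOCc2ccc(OC)cc2 | intermediate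
18 | lithium [(2R,4R,6E)-4,6-dimethyloct-6-en-2-yl]{(2R,3R)-3-[3-(4-methoxybenzyloxy)propyl]oxiran-2-yl}(pinacolato)borate | C/C=C(\C)C[C@H](C)C[C@@H](C)[B-]1(OC(C)(C)C(C)(C)O1)[C@H]2O[C@@H]2CCCOCc3ccc(OC)cc3.[Li+] | intermediate
19 | 2-[(4R,5R,6R,8R,10E)-1-[(4-methoxybenzyl)oxy]-6,8,10-trimethyl-4-(triethylsilyloxy)dodec-10-en-5-yl]-4,4,5,5-tetramethyl-1,3,2-dioxaborolane | C/C=C(\C)C[C@H](C)C[C@@H](C)[C@@H](B1OC(C)(C)C(C)(C)O1)[C@@H](CCCOCc2ccc(OC)cc2)O[Si](CC)(CC)CC | intermediate
20 | (4R,5R,6R,8R,10E)-1-[(4-methoxybenzyl)oxy]-6,8,10-trimethyl-4-(triethylsilyloxy)dodec-10-en-5-ol | C/C=C(\C)C[C@H](C)C[C@@H](C)[C@@H](O)[C@@H](CCCOCc1ccc(OC)cc1)O[Si](CC)(CC)CC | intermediate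
21 | (4R,5R,6R,8R,10E)-6,8,10-trimethyl-4-(triethylsilyloxy)dodec-10-ene-1,5-diol | C/C=C(\C)C[C@H](C)C[C@@H](C)[C@@H](O)[C@@H](CCCO)O[Si](CC)(CC)CC | intermediate
22 | (4R,5R,6R,8R,10E)-5-hydroxy-6,8,10-trimethyl-4-(triethylsilyloxy)dodec-10-enal | C/C=C(\C)C[C@H](C)C[C@@H](C)[C@@H](O)[C@@H](CCC=O)O[Si](CC)(CC)CC | intermediate
23 | (5R,6R)-6-[(2R,4R,6E)-4,6-dimethyloct-6-en-2-yl]-5-(triethylsilyloxy)tetrahydro-2H-pyran-2-ol (anomeric mixture) | C/C=C(\C)C[C@H](C)C[C@@H](C)[C@H]1OC(O)CC[C@H]1O[Si](CC)(CC)CC | intermediate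
24 | (5R,6R)-6-[(2R,4R,6E)-4,6-dimethyloct-6-en-2-yl]-5-(triethylsilyloxy)tetrahydro-2H-pyran-2-one | C/C=C(\C)C[C@H](C)C[C@@H](C)[C@H]1OC(=O)CC[C@H]1O[Si](CC)(CC)CC | intermediate
25 | (5R,6R)-6-[(2R,4R,6E)-4,6-dimethyloct-6-en-2-yl]-5-hydroxytetrahydro-2H-pyran-2-one | C/C=C(\C)C[C@H](C)C[C@@H](C)[C@H]1OC(=O)CC[C@H]1O | intermediate
26 | (5S)-5-{[(1S,2R,5S)-2-isopropyl-5-methylcyclohexyl]oxy}furan-2(5H)-one | C[C@H]1CC[C@@H]([C@H](C1)O[C@H]2OC(=O)C=C2)C(C)C | starting material
27 | (2-methylprop-1-en-1-yl)magnesium bromide | CC(C)=C[Mg]Br | starting material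
28 | (4R,5S)-5-{[(1S,2R,5S)-2-isopropyl-5-methylcyclohexyl]oxy}-4-(2-methylprop-1-en-1-yl)dihydrofuran-2(3H)-one | C[C@H]1CC[C@@H]([C@H](C1)O[C@H]2OC(=O)C[C@@H]2C=C(C)C)C(C)C | intermediate
29 | (R)-2-(2-methylprop-1-en-1-yl)butane-1,4-diol | CC(C)=C[C@H](CO)CCO | intermediate
30 | (R)-1,4-bis(tert-butyldimethylsilyloxy)-2-(2-methylprop-1-en-1-yl)butane | CC(C)=C[C@H](CO[Si](C)(C)C(C)(C)C)CCO[Si](C)(C)C(C)(C)C | intermediate
31 | (2E,4R)-6-(tert-butyldimethylsilyloxy)-4-[(tert-butyldimethylsilyloxy)methyl]-2-methylhex-2-en-1-ol | OC/C(C)=C/[C@H](CO[Si](C)(C)C(C)(C)C)CCO[Si](C)(C)C(C)(C)C | intermediate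
32 | (2E,4R)-6-(tert-butyldimethylsilyloxy)-4-[(tert-butyldimethylsilyloxy)methyl]-2-methylhex-2-enal | O=C/C(C)=C/[C@H](CO[Si](C)(C)C(C)(C)C)CCO[Si](C)(C)C(C)(C)C | intermediate
33 | malonic acid | OC(=O)CC(=O)O | starting material
34 | 2-{(2E,4R)-6-(tert-butyldimethylsilyloxy)-4-[(tert-butyldimethylsilyloxy)methyl]-2-methylhex-2-en-1-ylidene}malonic acid | OC(=O)C(C(=O)O)=C/C(C)=C/[C@H](CO[Si](C)(C)C(C)(C)C)CCO[Si](C)(C)C(C)(C)C | intermediate
35 | (2E,4E,6R)-8-(tert-butyldimethylsilyloxy)-6-[(tert-butyldimethylsilyloxy)methyl]-4-methylocta-2,4-dienoic acid | OC(=O)/C=C/C(C)=C/[C@H](CO[Si](C)(C)C(C)(C)C)CCO[Si](C)(C)C(C)(C)C | intermediate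
36 | mixed anhydride of 35 and 2,4,6-trichlorobenzoic acid | O=C(OC(=O)/C=C/C(C)=C/[C@H](CO[Si](C)(C)C(C)(C)C)CCO[Si](C)(C)C(C)(C)C)c1c(Cl)cc(Cl)cc1Cl | intermediate
37 | (2R,3R)-2-[(2R,4R,6E)-4,6-dimethyloct-6-en-2-yl]-6-oxotetrahydro-2H-pyran-3-yl (2E,4E,6R)-8-(tert-butyldimethylsilyloxy)-6-[(tert-butyldimethylsilyloxy)methyl]-4-methylocta-2,4-dienoate | C/C=C(\C)C[C@H](C)C[C@@H](C)[C@H]1OC(=O)CC[C@H]1OC(=O)/C=C/C(C)=C/[C@H](CO[Si](C)(C)C(C)(C)C)CCO[Si](C)(C)C(C)(C)C | intermediate
38 | (2R,3R)-2-[(2R,4R,6E)-4,6-dimethyloct-6-en-2-yl]-6-oxotetrahydro-2H-pyran-3-yl (2E,4E,6R)-8-hydroxy-6-(hydroxymethyl)-4-methylocta-2,4-dienoate | C/C=C(\C)C[C@H](C)C[C@@H](C)[C@H]1OC(=O)CC[C@H]1OC(=O)/C=C/C(C)=C/[C@H](CO)CCO | target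

Total step count: 18.
Longest linear sequence: 10 steps (1, 2, 3, 4, 8, 9, 10, 11, 17, 18).

Steps most likely to fail

Step 8. Capture of the transient oxiranyl lithium by the hindered secondary boronic ester may be too slow, so that the carbenoid is lost by β-elimination or dimerisation, and the β-oxido boronate may eliminate to an alkene before it is silylated. The fallback sets out from 12 and comes back at 25. Matteson homologation of 12 with LiCHCl2 still forms the same carbon–carbon bond by 1,2-shift and gives 2-[(2R,4R,6E)-1-chloro-2,4,6-trimethyloct-6-en-1-yl]-4,4,5,5-tetramethyl-1,3,2-dioxaborolane F1. Buffered oxidation with NaBO3 converts it into (2R,4R,6E)-2,4,6-trimethyloct-6-enal F2. Reagent-controlled alkoxyallylboration with the (Z)-γ-(methoxymethoxy)allyl diisopinocampheylborane enantiomer that attacks the required aldehyde face (made from allyl methoxymethyl ether, s-BuLi, Ipc2BOMe and BF3·OEt2) should give the syn-diol monoether (3R,4R,5R,7R,9E)-3-(methoxymethoxy)-5,7,9-trimethylundeca-1,9-dien-4-ol F3. Hydroboration of the terminal alkene with 9-BBN and NaOH/H2O2 work-up gives (4R,5R,6R,8R,10E)-4-(methoxymethoxy)-6,8,10-trimethyldodec-10-ene-1,5-diol F4. TEMPO/PhI(OAc)2 closes this to (5R,6R)-6-[(2R,4R,6E)-4,6-dimethyloct-6-en-2-yl]-5-(methoxymethoxy)tetrahydro-2H-pyran-2-one F5, and Me2BBr in CH2Cl2 at −78 °C removes the acetal to give 25.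

Step 17. Under the basic acylation conditions the cis-hydroxy lactone may contract to the γ-lactone by translactonisation faster than the hindered hydroxyl is acylated, and the activated dienoic acid may lose its alkene geometry. The fallback sets out from 25 and comes back at 37. The alcohol is esterified with the small diethylphosphonoacetic acid (DCC, cat. DMAP, CH2Cl2, 0 °C) to (2R,3R)-2-[(2R,4R,6E)-4,6-dimethyloct-6-en-2-yl]-6-oxotetrahydro-2H-pyran-3-yl 2-(diethoxyphosphoryl)acetate F6. A Horner–Wadsworth–Emmons olefination with enal 32 under Masamune–Roush conditions (LiCl, i-Pr2NEt, MeCN) then builds the (2E,4E)-dienoate in place and gives 37; acid 35 and step 16 are not needed.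

Step 15. The ene oxidation may stall at the hindered isobutenyl group, run on to over-oxidised products, or cleave silyl ethers through acidic selenium species. The fallback sets out from 30 and comes back at 32. Ozonolysis (O3, CH2Cl2, −78 °C; then PPh3) cuts the alkene to (S)-4-(tert-butyldimethylsilyloxy)-2-[(tert-butyldimethylsilyloxy)methyl]butanal F7, and Wittig olefination with 2-(triphenylphosphoranylidene)propanal (toluene, 80 °C) gives the (E)-enal 32.

Further compounds
F1 | step 8 | 2-[(2R,4R,6E)-1-chloro-2,4,6-trimethyloct-6-en-1-yl]-4,4,5,5-tetramethyl-1,3,2-dioxaborolane (mixture at C1) | C/C=C(\C)C[C@H](C)C[C@@H](C)C(Cl)B1OC(C)(C)C(C)(C)O1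
F2 | step 8 | (2R,4R,6E)-2,4,6-trimethyloct-6-enal | C/C=C(\C)C[C@H](C)C[C@@H](C)C=O
F3 | step 8 | (3R,4R,5R,7R,9E)-3-(methoxymethoxy)-5,7,9-trimethylundeca-1,9-dien-4-ol | C/C=C(\C)C[C@H](C)C[C@@H](C)[C@@H](O)[C@@H](C=C)OCOC
F4 | step 8 | (4R,5R,6R,8R,10E)-4-(methoxymethoxy)-6,8,10-trimethyldodec-10-ene-1,5-diol | C/C=C(\C)C[C@H](C)C[C@@H](C)[C@@H](O)[C@@H](CCCO)OCOC
F5 | step 8 | (5R,6R)-6-[(2R,4R,6E)-4,6-dimethyloct-6-en-2-yl]-5-(methoxymethoxy)tetrahydro-2H-pyran-2-one | C/C=C(\C)C[C@H](C)C[C@@H](C)[C@H]1OC(=O)CC[C@H]1OCOC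
F6 | step 17 | (2R,3R)-2-[(2R,4R,6E)-4,6-dimethyloct-6-en-2-yl]-6-oxotetrahydro-2H-pyran-3-yl 2-(diethoxyphosphoryl)acetate | C/C=C(\C)C[C@H](C)C[C@@H](C)[C@H]1OC(=O)CC[C@H]1OC(=O)CP(=O)(OCC)OCC
F7 | step 15 | (S)-4-(tert-butyldimethylsilyloxy)-2-[(tert-butyldimethylsilyloxy)methyl]butanal | O=C[C@H](CO[Si](C)(C)C(C)(C)C)CCO[Si](C)(C)C(C)(C)C
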